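**Retrosynthetic overview**

- Target 4 is an acyclic ester carrying two 3,4-dimethoxyphenyl rings (ring A on the alcohol half, ring B on the acid half). Both rings are bought; no ring is formed.
- The strategy rests on the saturated three-carbon chain O–CH2–CH2–CH2–C(ring A), a hydrogenated cinnamyl group. Retro-hydrogenation gives the (E)-cinnamyl ester 3.
- The ester O–CH2 bond of 3 is disconnected by allylic C–H acyloxylation with allylic transposition. This leads to methyl eugenol 1, whose CH2–CH=CH2 group becomes CH=CH–CH2–O, and to acid 2, used without activation.
- Order: step 1 forms the C–O bond, step 2 saturates the alkene.

Key step: step 1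

Assumption: methyl eugenol and 3-(3,4-dimethoxyphenyl)propanoic acid are bought and used as received; the target has no stereocentre, and the (E) geometry of 3 is erased in step 2.

**Route**

Step 1
Reactants: 1 methyl eugenol (4-allyl-1,2-dimethoxybenzene); 2 3-(3,4-dimethoxyphenyl)propanoic acid
Product: 3 (E)-3-(3,4-dimethoxyphenyl)prop-2-en-1-yl 3-(3,4-dimethoxyphenyl)propanoate
Conditions: Pd(CH3CN)4(BF4)2 (10 mol %), DMSO (1.4 equiv), iPr2NEt (0.7 equiv), 1,4-benzoquinone (2 equiv), 2 (1.5 equiv), 4 Å MS, CH2Cl2, 41 °C
Reagents that add atoms: none
Why: Sulfoxide-ligated divalent palladium binds the terminal alkene of 1 and cleaves the CH2 hydrogen that is both benzylic and allylic, giving a 1-aryl-π-allylpalladium species; the carboxylate of 2, freed by iPr2NEt, attacks the unsubstituted terminus so that the ester O–CH2 bond forms at the former vinyl carbon with allylic transposition, and benzoquinone returns zerovalent palladium to divalent palladium. The closest known reaction type is the palladium/sulfoxide-catalysed linear allylic C–H esterification of terminal alkenes with carboxylic acids under benzoquinone and amine base, and allylarenes are established substrates of palladium-catalysed allylic acyloxylation. No ring is closed and no stereocentre is created; the (E) geometry follows from the π-allyl complex with the aryl group syn. The step needs linear over branched selectivity, which the substrate secures because attack at the CH2 terminus avoids the hindered benzylic carbon and keeps the new alkene conjugated with the electron-rich dimethoxyphenyl ring. The acetate-free palladium salt leaves 2 as the only carboxylate, monodentate DMSO is chosen over a chelating bis-sulfoxide (which tends to steer alkyl-substituted alkenes toward branched esters), and the molecular sieves suppress Wacker-type oxidation.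

Step 2
Reactants: 3 (E)-3-(3,4-dimethoxyphenyl)prop-2-en-1-yl 3-(3,4-dimethoxyphenyl)propanoate
Product: 4 3-(3,4-dimethoxyphenyl)propyl 3-(3,4-dimethoxyphenyl)propanoate
Conditions: H2 (1 atm), RhCl(PPh3)3 (5 mol %), toluene/EtOH (1:1), rt
Reagents that add atoms: none
Why: Homogeneous hydrogenation with RhCl(PPh3)3 should add H2 across the 1,2-disubstituted styrenyl alkene through a rhodium dihydride–alkene complex, without the hydrogenolysis of the cinnamyl C–O bond that a palladium-on-carbon surface would risk; the ester and the aryl methyl ethers are inert and no stereocentre arises.

**Compound list**

1 | methyl eugenol (4-allyl-1,2-dimethoxybenzene) | COc1ccc(CC=C)cc1OC | starting material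
2 | 3-(3,4-dimethoxyphenyl)propanoic acid | COc1ccc(CCC(=O)O)cc1OC | starting material
3 | (E)-3-(3,4-dimethoxyphenyl)prop-2-en-1-yl 3-(3,4-dimethoxyphenyl)propanoate | COc1ccc(/C=C/COC(=O)CCc2ccc(OC)c(OC)c2)cc1OC | intermediate
4 | 3-(3,4-dimethoxyphenyl)propyl 3-(3,4-dimethoxyphenyl)propanoate | COc1ccc(CCCOC(=O)CCc2ccc(OC)c(OC)c2)cc1OC | target

**Step count**

Total step count: 2
Longest linear sequence: 2 steps (1 or 2 → 3 → 4)

**Steps most likely to fail**

The route has only two steps, so both are ranked and no third step exists.

1. Step 1. The terminal alkene of 1 may migrate into conjugation with ring A through palladium hydride addition and elimination, giving an internal propenylarene that no longer undergoes C–H cleavage. Adventitious water may divert the alkene into Wacker-type oxidation. The catalyst may precipitate as palladium metal before conversion is complete, and some attack at the benzylic terminus may give branched ester. The fallback abandons C–H oxidation for acylation of a preformed alcohol. It sets out from 2: one portion of 2 is reduced with BH3·THF (THF, 0 °C to rt, aqueous quench) to 3-(3,4-dimethoxyphenyl)propan-1-ol F1. F1 is then joined to a second portion of 2 by Steglich esterification (DCC, catalytic DMAP, CH2Cl2, 0 °C to rt). This comes back to the route at 4 and makes step 2 unnecessary.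

2. Step 2. Turnover may be slow on the conjugated, disubstituted alkene flanked by an electron-rich ring. Prolonged exposure to monovalent rhodium may then allow ionisation of the cinnamyl ester, with loss of the acyloxy group, or migration of the double bond; migration toward oxygen would give an enol ester that hydrogenates to the same product 4. The fallback replaces metal-catalysed hydrogenation by metal-free concerted hydrogen transfer, which has no pathway to C–O cleavage. It sets out from 3, which is treated with diimide generated in the flask from 2-nitrobenzenesulfonohydrazide and Et3N (CH2Cl2, rt, reagent added in portions). This comes back to the route at 4 and makes no new compound (F0).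

**Further compounds**

F1 | step 1 | 3-(3,4-dimethoxyphenyl)propan-1-ol | COc1ccc(CCCO)cc1OC
F0 | step 2 | none | none
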